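## Retrosynthetic overview

1. Target 29 comes from a Schenck ene reaction on the Δ4 angelate 28 (C5–OOH, C4=C15). 28 comes from dienone 17 by C1=C2 hydrogenation, Luche reduction, α-methylenation of the C7 acetate arm and angeloylation.
2. The strategy rests on ring A (C1–C5, C10): it carries oxygen on C3, a methyl on C4 and the methyl-bearing quaternary C10 para to that oxygen, so it is a masked 2,4-dimethylphenol and C10 can be alkylated as an arene carbon.
3. Key disconnection C9–C10: the phenolate of iodo ester 15 closes ring B by para ipso-alkylation to give 17. Ring A is carried as the arene from the start; ring B is the only ring formed.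
4. 15 comes from TMSI opening of (S)-lactone 13, made by CuH asymmetric conjugate reduction of unsaturated lactone 12, itself from Negishi coupling of benzylic zinc 11 with enol triflate 10.
5. The arene comes from 2,6-dimethylbenzoic acid 1 by nitration, reduction, diazotisation and MOM protection.

Key step: step 11

Remark: positions are given in eudesmane numbering (ring A = C1–C5, C10; ring B = C5–C10; C14 on C10, C15 on C4, side chain C11–C13 on C7).
Assumption: the sense of induction of the CuH/p-tol-BINAP reduction in step 9 is assigned on the first run, and the ligand antipode that gives (4S)-13 is used.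

## Route

Step 1
Reactants: 1 2,6-dimethylbenzoic acid
Product: 2 2,6-dimethyl-3-nitrobenzoic acid
Conditions: fuming HNO3, conc. H2SO4, 0 °C → rt
Reagents that add atoms: nitric acid, O[N+](=O)[O-]
Why: Electrophilic aromatic nitration; the equivalent positions C3/C5 are ortho/para to the methyl groups and meta to CO2H, so a single mononitro acid should form.

Step 2
Reactants: 2 2,6-dimethyl-3-nitrobenzoic acid
Product: 3 3-amino-2,6-dimethylbenzoic acid
Conditions: H2 (1 atm), 10% Pd/C, MeOH, rt
Reagents that add atoms: none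
Why: Catalytic hydrogenation of a nitroarene to the aniline, which leaves the acid and the ring untouched.

Step 3
Reactants: 3 3-amino-2,6-dimethylbenzoic acid
Product: 5 3-hydroxy-2,6-dimethylbenzoic acid, via arenediazonium hydrogensulfate 4 (not isolated)
Conditions: NaNO2, aq. H2SO4, 0 °C; then 40% aq. H2SO4, 100 °C
Reagents that add atoms: water, O
Why: Diazotisation followed by thermal hydrolysis of the diazonium salt in hot dilute acid replaces NH2 by OH.

Step 4
Reactants: 5 3-hydroxy-2,6-dimethylbenzoic acid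
Product: 6 methoxymethyl 3-(methoxymethoxy)-2,6-dimethylbenzoate
Conditions: MOMCl, i-Pr2NEt, CH2Cl2, 0 °C → rt
Reagents that add atoms: chloromethyl methyl ether, COCCl
Why: Williamson-type O-alkylation of both the phenoxide and the carboxylate; carboxylate O-alkylation is not slowed by the two ortho methyl groups.

Step 5
Reactants: 6 methoxymethyl 3-(methoxymethoxy)-2,6-dimethylbenzoate
Product: 7 [3-(methoxymethoxy)-2,6-dimethylphenyl]methanol
Conditions: LiAlH4, THF, 0 °C → reflux
Reagents that add atoms: none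
Why: Hydride reduction of the ester to the benzylic alcohol; the aryl MOM ether is inert to LiAlH4.

Step 6
Reactants: 7 [3-(methoxymethoxy)-2,6-dimethylphenyl]methanol
Product: 8 2-(chloromethyl)-4-(methoxymethoxy)-1,3-dimethylbenzene
Conditions: PPh3, NCS, THF, 0 °C → rt
Reagents that add atoms: N-chlorosuccinimide, O=C1CCC(=O)N1Cl
Why: Appel-type chlorination through the alkoxyphosphonium salt under neutral conditions, so the acid-labile MOM ether should survive.

Step 7
Reactants: 9 oxane-2,4-dione
Product: 10 6-oxo-3,6-dihydro-2H-pyran-4-yl trifluoromethanesulfonate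
Conditions: Tf2O, Et3N, CH2Cl2, −78 °C
Reagents that add atoms: trifluoromethanesulfonic anhydride, O=S(=O)(OS(=O)(=O)C(F)(F)F)C(F)(F)F
Why: O-sulfonylation of the enol of the β-keto lactone at the C4 oxygen gives the vinylogous acyl triflate.

Step 8
Reactants: 8 2-(chloromethyl)-4-(methoxymethoxy)-1,3-dimethylbenzene; 10 6-oxo-3,6-dihydro-2H-pyran-4-yl trifluoromethanesulfonate
Product: 12 4-{[3-(methoxymethoxy)-2,6-dimethylphenyl]methyl}-5,6-dihydro-2H-pyran-2-one, via benzylic zinc chloride 11 (not isolated)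
Conditions: Zn dust, LiCl, THF, rt; then 10, Pd(OAc)2 (2 mol %), SPhos (4 mol %), THF, rt
Reagents that add atoms: none
Why: LiCl-promoted zinc insertion into the benzylic chloride followed by Negishi sp3–sp2 coupling with the alkenyl triflate forms the C6–C7 bond.

Step 9
Reactants: 12 4-{[3-(methoxymethoxy)-2,6-dimethylphenyl]methyl}-5,6-dihydro-2H-pyran-2-one
Product: 13 (4S)-4-{[3-(methoxymethoxy)-2,6-dimethylphenyl]methyl}oxan-2-one
Conditions: CuCl2·2H2O (5 mol %), p-tol-BINAP (5 mol %, antipode giving 4S), NaOt-Bu (cat.), PMHS, t-AmOH, toluene, 0 °C → rt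
Reagents that add atoms: none
Why: CuH-catalysed asymmetric conjugate reduction of a β-substituted unsaturated lactone; the bisphosphine-ligated copper hydride delivers hydride to the β-carbon (C7) on one enantiotopic face, which sets this centre under ligand control.

Step 10
Reactants: 13 (4S)-4-{[3-(methoxymethoxy)-2,6-dimethylphenyl]methyl}oxan-2-one
Product: 15 methyl (3R)-3-[(3-hydroxy-2,6-dimethylphenyl)methyl]-5-iodopentanoate, via bis-silylated iodo acid 14 (not isolated)
Conditions: TMSI (3 equiv), CH2Cl2, 0 °C → rt; then MeOH, rt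
Reagents that add atoms: iodotrimethylsilane, C[Si](C)(C)I; methanol, CO
Why: Iodide opens the O-silylated lactone by SN2 attack at the O–CH2 carbon (C9) and TMSI also cleaves the MOM acetal; methanol then frees the phenol and the HI formed drives Fischer esterification, with C7 untouched (the descriptor changes to R only through the priority change).

Step 11
Reactants: 15 methyl (3R)-3-[(3-hydroxy-2,6-dimethylphenyl)methyl]-5-iodopentanoate
Product: 17 methyl 2-[(2R,4aS)-4a,8-dimethyl-7-oxo-1,2,3,4,4a,7-hexahydronaphthalen-2-yl]acetate, via potassium phenolate 16 (not isolated)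
Conditions: KOt-Bu (1.0 equiv), t-BuOH, 0.005 M, 82 °C
Reagents that add atoms: none
Why: Deprotonation gives phenolate 16, an ambident nucleophile whose para carbon C10 displaces iodide from C9 in an intramolecular SN2 reaction, forming C9–C10, closing ring B and leaving the cross-conjugated cyclohexa-2,5-dienone with the angular methyl. The closest known reaction type is the Ar2-6 alkylation of phenolates through the para carbon, which gives 4a-alkyl dienones; ring B closes in a 6-(enolendo)-exo-tet mode. The new stereocentre C10 is controlled by C7: in the chair-like transition state the new bond forms perpendicular to the arene plane, the C10 methyl is pushed into the axial position of ring B and the CH2CO2Me group on C7 stays equatorial, which places methyl and side chain cis (4aS with 2R). The step needs C- over O-alkylation, para over ortho ipso attack and cyclisation over dimerisation. O-alkylation would require a strained eight-membered meta-bridged ether; the ortho carbon C4 lies between the solvated, K+-paired oxygen and C5, whereas C10 has the unsubstituted C1 as neighbour and the larger HOMO coefficient, so para attack is expected but must be confirmed; high dilution suppresses intermolecular O-alkylation. One equivalent of base is consumed by the phenol, so the methyl ester should stay unenolised.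

Step 12
Reactants: 17 methyl 2-[(2R,4aS)-4a,8-dimethyl-7-oxo-1,2,3,4,4a,7-hexahydronaphthalen-2-yl]acetate
Product: 18 methyl 2-[(2R,4aS)-4a,8-dimethyl-7-oxo-1,2,3,4,4a,5,6,7-octahydronaphthalen-2-yl]acetate
Conditions: H2 (1 atm), RhCl(PPh3)3 (10 mol %), benzene/EtOH, rt
Reagents that add atoms: none
Why: Homogeneous hydrogenation with RhCl(PPh3)3 should reduce the disubstituted C1=C2 alkene of the cross-conjugated dienone and leave the tetrasubstituted C4=C5 alkene and the ester alone.

Step 13
Reactants: 18 methyl 2-[(2R,4aS)-4a,8-dimethyl-7-oxo-1,2,3,4,4a,5,6,7-octahydronaphthalen-2-yl]acetate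
Product: 19 methyl 2-[(2R,4aS,7S)-7-hydroxy-4a,8-dimethyl-1,2,3,4,4a,5,6,7-octahydronaphthalen-2-yl]acetate
Conditions: NaBH4, CeCl3·7H2O, MeOH, −78 → 0 °C
Reagents that add atoms: none
Why: Luche 1,2-reduction; hydride should add axially from the α-face, opposite the axial C10 methyl, giving the equatorial 3β (7S) allylic alcohol without conjugate reduction.

Step 14
Reactants: 19 methyl 2-[(2R,4aS,7S)-7-hydroxy-4a,8-dimethyl-1,2,3,4,4a,5,6,7-octahydronaphthalen-2-yl]acetate
Product: 20 methyl 2-[(2R,4aS,7S)-7-[(tert-butyldimethylsilyl)oxy]-4a,8-dimethyl-1,2,3,4,4a,5,6,7-octahydronaphthalen-2-yl]acetate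
Conditions: TBSCl, imidazole, DMF, rt
Reagents that add atoms: tert-butyldimethylsilyl chloride, CC(C)(C)[Si](C)(C)Cl
Why: Silylation masks the alcohol before the strong-base step.

Step 15
Reactants: 20 methyl 2-[(2R,4aS,7S)-7-[(tert-butyldimethylsilyl)oxy]-4a,8-dimethyl-1,2,3,4,4a,5,6,7-octahydronaphthalen-2-yl]acetate
Product: 22 methyl (2RS)-3-(dimethylamino)-2-[(2R,4aS,7S)-7-[(tert-butyldimethylsilyl)oxy]-4a,8-dimethyl-1,2,3,4,4a,5,6,7-octahydronaphthalen-2-yl]propanoate, via lithium ester enolate 21 (not isolated)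
Conditions: LDA, THF, −78 °C; then Me2N=CH2+ I−, −78 °C → rt
Reagents that add atoms: dimethyl(methylidene)ammonium iodide, C=[N+](C)C.[I-]
Why: Mannich reaction of the ester enolate with the iminium salt adds C13; the C11 epimers are of no consequence because C11 becomes sp2 in the next step.

Step 16
Reactants: 22 methyl (2RS)-3-(dimethylamino)-2-[(2R,4aS,7S)-7-[(tert-butyldimethylsilyl)oxy]-4a,8-dimethyl-1,2,3,4,4a,5,6,7-octahydronaphthalen-2-yl]propanoate
Product: 24 methyl 2-[(2R,4aS,7S)-7-[(tert-butyldimethylsilyl)oxy]-4a,8-dimethyl-1,2,3,4,4a,5,6,7-octahydronaphthalen-2-yl]prop-2-enoate, via trimethylammonium iodide 23 (not isolated)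
Conditions: MeI, MeOH, rt; then DBU, CH2Cl2, rt
Reagents that add atoms: none
Why: N-methylation followed by Hofmann-type β-elimination (E1cB through the ester enolate) gives the α-methylene ester.

Step 17
Reactants: 24 methyl 2-[(2R,4aS,7S)-7-[(tert-butyldimethylsilyl)oxy]-4a,8-dimethyl-1,2,3,4,4a,5,6,7-octahydronaphthalen-2-yl]prop-2-enoate
Product: 25 methyl 2-[(2R,4aS,7S)-7-hydroxy-4a,8-dimethyl-1,2,3,4,4a,5,6,7-octahydronaphthalen-2-yl]prop-2-enoate
Conditions: TBAF, AcOH, THF, rt
Reagents that add atoms: none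
Why: Fluoride desilylation buffered with acetic acid should free the allylic alcohol without conjugate addition to the acrylate or ionisation at C3.

Step 18
Reactants: 25 methyl 2-[(2R,4aS,7S)-7-hydroxy-4a,8-dimethyl-1,2,3,4,4a,5,6,7-octahydronaphthalen-2-yl]prop-2-enoate; 26 angelic acid
Product: 28 methyl 2-[(2R,4aS,7S)-4a,8-dimethyl-7-{[(2Z)-2-methylbut-2-enoyl]oxy}-1,2,3,4,4a,5,6,7-octahydronaphthalen-2-yl]prop-2-enoate, via mixed anhydride 27 (not isolated)
Conditions: 2,4,6-Cl3C6H2COCl, Et3N, toluene, rt; then 25, toluene, 80 °C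
Reagents that add atoms: none
Why: Yamaguchi esterification through the mixed trichlorobenzoic anhydride without DMAP, conditions under which the Z (angelate) geometry should be kept; the C3–O bond is not broken, so C3 keeps its configuration.

Step 19
Reactants: 28 methyl 2-[(2R,4aS,7S)-4a,8-dimethyl-7-{[(2Z)-2-methylbut-2-enoyl]oxy}-1,2,3,4,4a,5,6,7-octahydronaphthalen-2-yl]prop-2-enoate
Product: 29 methyl 2-[(2R,4aS,7S,8aS)-8a-hydroperoxy-4a-methyl-8-methylidene-7-{[(2Z)-2-methylbut-2-enoyl]oxy}decahydronaphthalen-2-yl]prop-2-enoate (CNP0137897.1)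
Conditions: O2, hν (visible), tetraphenylporphyrin (cat.), CH2Cl2, −20 °C
Reagents that add atoms: dioxygen, O=O
Why: Schenck ene reaction; singlet oxygen should approach the tetrasubstituted C4=C5 alkene from the α-face anti to the axial C10 methyl, bond to C5 and take a hydrogen from the freely rotating C15 methyl (H-3α is geminal to the acyloxy group and H-6α lies near the alkene plane), which sets 5α-OOH (8aS) and the C4=C15 methylidene, while the electron-poor acrylate and angelate alkenes do not react.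

## Compound list

1 | 2,6-dimethylbenzoic acid | Cc1cccc(C)c1C(=O)O | starting material
2 | 2,6-dimethyl-3-nitrobenzoic acid | Cc1ccc([N+](=O)[O-])c(C)c1C(=O)O | intermediate
3 | 3-amino-2,6-dimethylbenzoic acid | Cc1ccc(N)c(C)c1C(=O)O | intermediate
4 | 3-carboxy-2,4-dimethylbenzenediazonium hydrogensulfate (not isolated) | Cc1ccc([N+]#N)c(C)c1C(=O)O.OS(=O)(=O)[O-] | intermediate
5 | 3-hydroxy-2,6-dimethylbenzoic acid | Cc1ccc(O)c(C)c1C(=O)O | intermediate
6 | methoxymethyl 3-(methoxymethoxy)-2,6-dimethylbenzoate | COCOC(=O)c1c(C)ccc(OCOC)c1C | intermediate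
7 | [3-(methoxymethoxy)-2,6-dimethylphenyl]methanol | COCOc1ccc(C)c(CO)c1C | intermediate
8 | 2-(chloromethyl)-4-(methoxymethoxy)-1,3-dimethylbenzene | COCOc1ccc(C)c(CCl)c1C | intermediate
9 | oxane-2,4-dione (dihydro-2H-pyran-2,4(3H)-dione) | O=C1CC(=O)CCO1 | starting material
10 | 6-oxo-3,6-dihydro-2H-pyran-4-yl trifluoromethanesulfonate | O=C1C=C(OS(=O)(=O)C(F)(F)F)CCO1 | intermediate
11 | {[3-(methoxymethoxy)-2,6-dimethylphenyl]methyl}zinc chloride (not isolated) | COCOc1ccc(C)c(C[Zn]Cl)c1C | intermediate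
12 | 4-{[3-(methoxymethoxy)-2,6-dimethylphenyl]methyl}-5,6-dihydro-2H-pyran-2-one | COCOc1ccc(C)c(CC2=CC(=O)OCC2)c1C | intermediate
13 | (4S)-4-{[3-(methoxymethoxy)-2,6-dimethylphenyl]methyl}oxan-2-one | O=C1C[C@@H](Cc2c(C)ccc(OCOC)c2C)CCO1 | intermediate
14 | trimethylsilyl (3R)-3-{[2,6-dimethyl-3-(trimethylsilyloxy)phenyl]methyl}-5-iodopentanoate (not isolated) | C[Si](C)(C)OC(=O)C[C@@H](Cc1c(C)ccc(O[Si](C)(C)C)c1C)CCI | intermediate
15 | methyl (3R)-3-[(3-hydroxy-2,6-dimethylphenyl)methyl]-5-iodopentanoate | COC(=O)C[C@@H](Cc1c(C)ccc(O)c1C)CCI | intermediate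
16 | potassium phenolate of 15 (not isolated) | COC(=O)C[C@@H](Cc1c(C)ccc([O-])c1C)CCI.[K+] | intermediate
17 | methyl 2-[(2R,4aS)-4a,8-dimethyl-7-oxo-1,2,3,4,4a,7-hexahydronaphthalen-2-yl]acetate (10β-methyl, 7β side chain) | COC(=O)C[C@@H]1CC[C@@]2(C)C=CC(=O)C(C)=C2C1 | intermediate
18 | methyl 2-[(2R,4aS)-4a,8-dimethyl-7-oxo-1,2,3,4,4a,5,6,7-octahydronaphthalen-2-yl]acetate | COC(=O)C[C@@H]1CC[C@@]2(C)CCC(=O)C(C)=C2C1 | intermediate
19 | methyl 2-[(2R,4aS,7S)-7-hydroxy-4a,8-dimethyl-1,2,3,4,4a,5,6,7-octahydronaphthalen-2-yl]acetate (3β-OH) | COC(=O)C[C@@H]1CC[C@@]2(C)CC[C@H](O)C(C)=C2C1 | intermediate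
20 | TBS ether of 19, methyl 2-[(2R,4aS,7S)-7-[(tert-butyldimethylsilyl)oxy]-4a,8-dimethyl-1,2,3,4,4a,5,6,7-octahydronaphthalen-2-yl]acetate | COC(=O)C[C@@H]1CC[C@@]2(C)CC[C@H](O[Si](C)(C)C(C)(C)C)C(C)=C2C1 | intermediate
21 | lithium ester enolate of 20 (not isolated) | COC([O-])=C[C@@H]1CC[C@@]2(C)CC[C@H](O[Si](C)(C)C(C)(C)C)C(C)=C2C1.[Li+] | intermediate
22 | methyl (2RS)-3-(dimethylamino)-2-[(2R,4aS,7S)-7-[(tert-butyldimethylsilyl)oxy]-4a,8-dimethyl-1,2,3,4,4a,5,6,7-octahydronaphthalen-2-yl]propanoate | COC(=O)C(CN(C)C)[C@@H]1CC[C@@]2(C)CC[C@H](O[Si](C)(C)C(C)(C)C)C(C)=C2C1 | intermediate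
23 | N-methyl ammonium iodide of 22 (not isolated) | COC(=O)C(C[N+](C)(C)C)[C@@H]1CC[C@@]2(C)CC[C@H](O[Si](C)(C)C(C)(C)C)C(C)=C2C1.[I-] | intermediate
24 | methyl 2-[(2R,4aS,7S)-7-[(tert-butyldimethylsilyl)oxy]-4a,8-dimethyl-1,2,3,4,4a,5,6,7-octahydronaphthalen-2-yl]prop-2-enoate | C=C(C(=O)OC)[C@@H]1CC[C@@]2(C)CC[C@H](O[Si](C)(C)C(C)(C)C)C(C)=C2C1 | intermediate
25 | methyl 2-[(2R,4aS,7S)-7-hydroxy-4a,8-dimethyl-1,2,3,4,4a,5,6,7-octahydronaphthalen-2-yl]prop-2-enoate | C=C(C(=O)OC)[C@@H]1CC[C@@]2(C)CC[C@H](O)C(C)=C2C1 | intermediate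
26 | angelic acid, (2Z)-2-methylbut-2-enoic acid | C/C=C(/C)C(=O)O | starting material
27 | (2Z)-2-methylbut-2-enoic 2,4,6-trichlorobenzoic anhydride (not isolated) | C/C=C(/C)C(=O)OC(=O)c1c(Cl)cc(Cl)cc1Cl | intermediate
28 | methyl 2-[(2R,4aS,7S)-4a,8-dimethyl-7-{[(2Z)-2-methylbut-2-enoyl]oxy}-1,2,3,4,4a,5,6,7-octahydronaphthalen-2-yl]prop-2-enoate | C=C(C(=O)OC)[C@@H]1CC[C@@]2(C)CC[C@H](OC(=O)/C(C)=C\C)C(C)=C2C1 | intermediate
29 | methyl 2-[(2R,4aS,7S,8aS)-8a-hydroperoxy-4a-methyl-8-methylidene-7-{[(2Z)-2-methylbut-2-enoyl]oxy}decahydronaphthalen-2-yl]prop-2-enoate (methyl 3β-angeloyloxy-5α-hydroperoxyeudesma-4(15),11(13)-dien-12-oate) | C=C(C(=O)OC)[C@@H]1CC[C@@]2(C)CC[C@H](OC(=O)/C(C)=C\C)C(=C)[C@]2(OO)C1 | target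

## Step count and risks

Total steps: 19. Longest linear sequence: 18 (steps 1–6 and 8–19; step 7 is the side branch).

Steps most likely to fail:

Step 11. The closure may go astray by ipso attack through the ortho carbon C4 (linearly conjugated dienone), by intermolecular O-alkylation, or by closure through the chair with the C7 chain axial (wrong face of C10). The fallback gives up dearomatisation and builds ring B as a cyclohexanone, onto which ring A is annulated (Robinson annulation under chiral-imine control). It sets out from triflate 10 and comes back at enone 18. Negishi coupling of 10 with (2-methylidenebutyl)zinc bromide would give 4-(2-methylidenebutyl)-5,6-dihydro-2H-pyran-2-one F1. CuH reduction as in step 9 would give (4S)-4-(2-methylidenebutyl)oxan-2-one F2, and ozonolysis (O3, then Me2S) would give (4R)-4-(2-oxobutyl)oxan-2-one F3. TMSI then MeOH would give methyl (3R)-3-(2-iodoethyl)-5-oxoheptanoate F4, and KOt-Bu would close the C9–C10 bond by ketone alkylation to methyl 2-[(1R)-4-methyl-3-oxocyclohexyl]acetate F5. Condensation with (R)-1-phenylethylamine would give methyl 2-[(1R)-4-methyl-3-{[(1R)-1-phenylethyl]imino}cyclohexyl]acetate F6, whose enamine tautomer adds to ethyl vinyl ketone under auxiliary control. Aqueous acetic acid would then release methyl 2-[(1R,4S)-4-methyl-3-oxo-4-(3-oxopentyl)cyclohexyl]acetate F7, and NaOMe/MeOH aldol condensation would give 18.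

Step 19. The ene reaction may take hydrogen from C3 or C6 instead of C15, or deliver oxygen to C4 or to the β-face. The fallback replaces it by an ionic sequence in which each stereochemical and regiochemical outcome is fixed by mechanism. It sets out from alcohol 25 and comes back at 29. Hydroxyl-directed epoxidation (VO(acac)2, t-BuOOH) would give methyl 4β,5β-epoxy-3β-hydroxyeudesm-11(13)-en-12-oate F8, and angeloylation as in step 18 would give methyl 3β-angeloyloxy-4β,5β-epoxyeudesm-11(13)-en-12-oate F9. Acid-catalysed perhydrolysis (ethereal H2O2, phosphomolybdic acid) should open the epoxide trans-diaxially at C5, remote from the acyloxy group, to methyl 3β-angeloyloxy-5α-hydroperoxy-4β-hydroxyeudesm-11(13)-en-12-oate F10. Silylation of the hydroperoxide (TESCl, imidazole) would give methyl 3β-angeloyloxy-4β-hydroxy-5α-(triethylsilylperoxy)eudesm-11(13)-en-12-oate F11. Syn-dehydration with the Burgess reagent can only use a C15 hydrogen (C5 has none and H-3 is anti) and would give methyl 3β-angeloyloxy-5α-(triethylsilylperoxy)eudesma-4(15),11(13)-dien-12-oate F12. HF·pyridine would then release 29.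

Step 18. The angeloyl unit may isomerise Z→E to the tiglate during activation, or acylation of the hindered allylic alcohol next to the C4 methyl may stall. The fallback builds the Z alkene on the ester instead of transferring a preformed angeloyl group. It sets out from alcohol 25 and comes back at 28. Esterification with 2-[bis(2,2,2-trifluoroethoxy)phosphoryl]propanoic acid (DCC, DMAP) would give methyl 3β-{2-[bis(2,2,2-trifluoroethoxy)phosphoryl]propanoyloxy}eudesma-4,11(13)-dien-12-oate F13. Still–Gennari olefination with acetaldehyde (KHMDS, 18-crown-6, THF, −78 °C) should then give the Z-configured angelate 28.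

Further compounds

F1 | step 11 | 4-(2-methylidenebutyl)-5,6-dihydro-2H-pyran-2-one | CCC(=C)CC1=CC(=O)OCC1
F2 | step 11 | (4S)-4-(2-methylidenebutyl)oxan-2-one | O=C1C[C@@H](CC(=C)CC)CCO1
F3 | step 11 | (4R)-4-(2-oxobutyl)oxan-2-one | O=C1C[C@@H](CC(=O)CC)CCO1
F4 | step 11 | methyl (3R)-3-(2-iodoethyl)-5-oxoheptanoate | COC(=O)C[C@@H](CC(=O)CC)CCI
F5 | step 11 | methyl 2-[(1R)-4-methyl-3-oxocyclohexyl]acetate (C4 epimers) | COC(=O)C[C@@H]1CCC(C)C(=O)C1
F6 | step 11 | methyl 2-[(1R)-4-methyl-3-{[(1R)-1-phenylethyl]imino}cyclohexyl]acetate | COC(=O)C[C@@H]1CCC(C)C(=N[C@H](C)c2ccccc2)C1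
F7 | step 11 | methyl 2-[(1R,4S)-4-methyl-3-oxo-4-(3-oxopentyl)cyclohexyl]acetate | COC(=O)C[C@@H]1CC[C@@](C)(CCC(=O)CC)C(=O)C1
F8 | step 19 | methyl 4β,5β-epoxy-3β-hydroxyeudesm-11(13)-en-12-oate | C=C(C(=O)OC)[C@@H]1CC[C@@]2(C)CC[C@H](O)[C@]3(C)O[C@]23C1
F9 | step 19 | methyl 3β-angeloyloxy-4β,5β-epoxyeudesm-11(13)-en-12-oate | C=C(C(=O)OC)[C@@H]1CC[C@@]2(C)CC[C@H](OC(=O)/C(C)=C\C)[C@]3(C)O[C@]23C1
F10 | step 19 | methyl 3β-angeloyloxy-5α-hydroperoxy-4β-hydroxyeudesm-11(13)-en-12-oate | C=C(C(=O)OC)[C@@H]1CC[C@@]2(C)CC[C@H](OC(=O)/C(C)=C\C)[C@](C)(O)[C@]2(OO)C1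
F11 | step 19 | methyl 3β-angeloyloxy-4β-hydroxy-5α-(triethylsilylperoxy)eudesm-11(13)-en-12-oate | C=C(C(=O)OC)[C@@H]1CC[C@@]2(C)CC[C@H](OC(=O)/C(C)=C\C)[C@](C)(O)[C@]2(OO[Si](CC)(CC)CC)C1
F12 | step 19 | methyl 3β-angeloyloxy-5α-(triethylsilylperoxy)eudesma-4(15),11(13)-dien-12-oate | C=C(C(=O)OC)[C@@H]1CC[C@@]2(C)CC[C@H](OC(=O)/C(C)=C\C)C(=C)[C@]2(OO[Si](CC)(CC)CC)C1
F13 | step 18 | methyl 3β-{2-[bis(2,2,2-trifluoroethoxy)phosphoryl]propanoyloxy}eudesma-4,11(13)-dien-12-oate | C=C(C(=O)OC)[C@@H]1CC[C@@]2(C)CC[C@H](OC(=O)C(C)P(=O)(OCC(F)(F)F)OCC(F)(F)F)C(C)=C2C1
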